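**Plan**

- Retrosynthesis: the cinnamyl arm is cut at its C=C bond (Horner–Wadsworth–Emmons) and at the CH2–CHO bond behind it (one-carbon Wittig homologation), which turns the exocyclic carbon on C3 into a lactone carbonyl. Then the C2–C3 bond of the oxane is cut, then O1–C2 (mixed acetal of a 4-silyloxybenzaldehyde), then the ArCH(OH)–C5 bond (anti-aldol).
- Enabling feature: the carbinol oxygen of the C5 arm and the exocyclic carbon on C3 can be joined into a six-membered lactone (O–CH(Ar)–C5–C4–C3–C=O). This temporary ring makes C3 an enolisable α-carbon and lets the oxane close only with the C3 and C5 arms cis, as a 3,7-dioxabicyclo[3.3.1]nonan-2-one. O1 next to the aryl-bearing C2 supplies an aryl-stabilised oxocarbenium ion.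
- Forward order: anti-aldol, δ-lactone (temporary ring), mixed acetal on the primary oxygen, closure of the oxane ring inside the bicycle, reductive opening of the lactone, homologation, olefination, desilylation.
- Stereochemistry: C5 and the carbinol carbon come from the auxiliary-controlled anti-aldol, C3 from the tether, C2 from a chair transition state with equatorial aryl, and the alkene from the E-selective olefination.

Key step: step 8

Remark: the SMILES is read as the all-cis (2R,3S,5R)-oxane with an (R)-configured benzylic carbinol, and the mixed acetal of step 8 is assumed to ionise by loss of methoxide (the other, reversible ionisation leads to no ring).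

**Step 1**
Reactants: 1 4-hydroxybenzaldehyde
Product: 2 4-(triisopropylsilyloxy)benzaldehyde
Conditions: i-Pr3SiCl, imidazole, DMF, rt
Reagents that add atoms: triisopropylsilyl chloride, CC(C)[Si](Cl)(C(C)C)C(C)C
Why: Imidazole-mediated silylation of a phenol; the triisopropylsilyl ether is chosen because it should survive LiOOH, amide bases, hydrides and ylides and still fall to fluoride at the end.

**Step 2**
Reactants: 2 4-(triisopropylsilyloxy)benzaldehyde
Product: 3 [4-(dimethoxymethyl)phenoxy]triisopropylsilane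
Conditions: HC(OMe)3, pyridinium p-toluenesulfonate (cat.), MeOH, rt
Reagents that add atoms: trimethyl orthoformate, COC(OC)OC
Why: Acid-catalysed acetalisation of an aromatic aldehyde, driven by the orthoformate as water scavenger.

**Step 3**
Reactants: 4 (4R)-4-benzyl-1,3-oxazolidin-2-one, 5 methyl 5-chloro-5-oxopentanoate
Product: 6 methyl 5-[(4R)-4-benzyl-2-oxo-1,3-oxazolidin-3-yl]-5-oxopentanoate
Conditions: n-BuLi, THF, −78 °C; then 5, −78 → 0 °C
Reagents that add atoms: none
Why: N-Acylation of the lithiated oxazolidinone by an acid chloride (standard loading of an Evans auxiliary); the remote methyl ester should be untouched at −78 °C.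

**Step 4**
Reactants: 6 imide, 2 4-(triisopropylsilyloxy)benzaldehyde
Product: 8 methyl (4S,5R)-4-{[(4R)-4-benzyl-2-oxo-1,3-oxazolidin-3-yl]carbonyl}-5-hydroxy-5-[4-(triisopropylsilyloxy)phenyl]pentanoate, via aldol trimethylsilyl ether 7 (not isolated)
Conditions: MgCl2 (0.2 equiv), Et3N, Me3SiCl, EtOAc, rt; then MeOH, pyridinium p-toluenesulfonate (cat.), 0 °C
Reagents that add atoms: none
Why: MgCl2-catalysed Evans anti-aldol with a non-enolisable aromatic aldehyde: the chelated (Z)-magnesium enolate of the imide is attacked on the face anti to the benzyl group (same sense as Evans alkylation), which sets (S) at the α-carbon, and the anti relation sets (R) at the carbinol carbon.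

**Step 5**
Reactants: 8 anti-aldol adduct
Product: 10 (2R,3S)-6-oxo-2-[4-(triisopropylsilyloxy)phenyl]oxane-3-carboxylic acid (cis), via hydroxy acid 9 (not isolated)
Conditions: LiOH, H2O2, THF/H2O, 0 °C; Na2SO3; 1 M HCl to pH 3 at 0 °C; then pyridinium p-toluenesulfonate (cat.), toluene, 50 °C
Reagents that add atoms: hydrogen peroxide (as LiOOH), OO
Why: LiOOH cleaves the exocyclic imide carbonyl selectively and the freed δ-hydroxy methyl ester lactonises under mild acid (only the δ-lactone is possible, since the new carboxyl is β to the hydroxyl); both operations are acyl substitutions, so neither stereocentre is touched.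

**Step 6**
Reactants: 10 lactone acid
Product: 11 (5R,6R)-5-(hydroxymethyl)-6-[4-(triisopropylsilyloxy)phenyl]oxan-2-one
Conditions: BH3·THF, THF, −10 °C → rt; MeOH quench
Reagents that add atoms: none
Why: Borane reduces a carboxylic acid through its acyloxyborane much faster than a lactone, the classic chemoselective reduction of lactone acids to hydroxymethyl lactones.

**Step 7**
Reactants: 11 hydroxymethyl lactone, 3 dimethyl acetal (excess)
Product: 12 (5R,6R)-5-({methoxy[4-(triisopropylsilyloxy)phenyl]methoxy}methyl)-6-[4-(triisopropylsilyloxy)phenyl]oxan-2-one (both epimers at the acetal carbon)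
Conditions: pyridinium p-toluenesulfonate (cat.), 5 Å molecular sieves, CH2Cl2, rt; Et3N quench; Et3N-deactivated silica
Reagents that add atoms: none
Why: Acid-catalysed transacetalisation with excess dimethyl acetal under removal of methanol should give mainly the mixed acetal; its acetal carbon becomes planar in the next step, so the epimer mixture is of no consequence.

**Step 8**
Reactants: 12 mixed acetal lactone
Product: 15 (1S,4R,5R,8R)-4,8-bis[4-(triisopropylsilyloxy)phenyl]-3,7-dioxabicyclo[3.3.1]nonan-2-one, via silyl ketene acetal 13 (not isolated), via oxocarbenium triflate 14 (not isolated)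
Conditions: LiN(i-Pr)2, Me3SiCl, THF, −78 °C; solvent switch to CH2Cl2 (high dilution); Me3SiOTf (cat.), 2,6-di-tert-butyl-4-methylpyridine, −78 → −40 °C
Reagents that add atoms: none
Why: LiN(i-Pr)2/Me3SiCl turns the δ-lactone into its cyclic silyl ketene acetal 13, and catalytic Me3SiOTf ionises the mixed benzylic acetal at the less hindered methoxy group to the aryl-stabilised (E)-oxocarbenium ion 14, which is trapped by the ketene acetal carbon C3. The closest known reaction type is the Me3SiOTf-catalysed Mukaiyama aldol addition of silyl ketene acetals to acetals, used intramolecularly for tetrahydropyran synthesis. The oxane ring closes in a 6-(enolexo)-exo-trig mode, and because the tether hangs from C5 of the lactone the product is necessarily the bridged 3,7-dioxabicyclo[3.3.1]nonan-2-one. C3 (C1 of the bicycle) is set by the tether: only the ketene acetal face syn to the axial CH2O arm can be reached, so the lactone carbonyl and the C5 carbinol arm become 1,3-cis on the new oxane. C2 (C8 of the bicycle) is set by a chair transition state of the (E)-oxocarbenium ion that keeps the aryl group equatorial, i.e. cis to the lactone bridge, which is the all-cis 2,3,5-pattern of the target. The step needs ring closure to beat intermolecular addition and loss of methoxide to beat loss of the lactone-bearing alkoxide; high dilution, the pre-organised cis-lactone (aryl equatorial, CH2O arm axial) and the low temperature should secure this, and the bridgehead C3–H of 15 cannot enolise afterwards.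

**Step 9**
Reactants: 15 bicyclic lactone
Product: 16 (1S,4R,5R,8R)-4,8-bis[4-(triisopropylsilyloxy)phenyl]-3,7-dioxabicyclo[3.3.1]nonan-2-ol (lactol, both epimers at C2 of the bicycle)
Conditions: i-Bu2AlH, CH2Cl2, −78 °C; aq. potassium sodium tartrate (KNaC4H4O6)
Reagents that add atoms: none
Why: Partial reduction of a lactone to the lactol through the aluminate that is stable at −78 °C; the bridgehead centre cannot epimerise.

**Step 10**
Reactants: 16 lactol, 17 (methoxymethyl)triphenylphosphonium chloride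
Product: 19 2-{(2R,3R,5R)-5-{(R)-hydroxy[4-(triisopropylsilyloxy)phenyl]methyl}-2-[4-(triisopropylsilyloxy)phenyl]oxan-3-yl}acetaldehyde, via enol ether 18 (not isolated)
Conditions: 17, KN(SiMe3)2, THF, 0 °C; then 16, 0 °C → rt; then 0.5 M aq. HCl/THF, 0 °C
Reagents that add atoms: water, O
Why: Wittig methoxymethylenation of the lactol through its hydroxy aldehyde form, then hydrolysis of the enol ether, is the standard one-carbon homologation of an aldehyde; the reactive ylide should trap the aldehyde before C3 epimerises, and cold dilute acid should spare the benzylic ether and alcohol (the product may rest partly as its seven-membered lactol).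

**Step 11**
Reactants: 20 diethyl (4-hydroxybenzyl)phosphonate
Product: 21 diethyl [4-(triisopropylsilyloxy)benzyl]phosphonate
Conditions: i-Pr3SiCl, imidazole, DMF, rt
Reagents that add atoms: triisopropylsilyl chloride, CC(C)[Si](Cl)(C(C)C)C(C)C
Why: Imidazole-mediated silylation of a phenol, as in step 1.

**Step 12**
Reactants: 19 homologated aldehyde, 21 benzylic phosphonate
Product: 22 (R)-[4-(triisopropylsilyloxy)phenyl]{(3R,5S,6R)-6-[4-(triisopropylsilyloxy)phenyl]-5-{(2E)-3-[4-(triisopropylsilyloxy)phenyl]prop-2-en-1-yl}oxan-3-yl}methanol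
Conditions: 21 (excess), NaH, 15-crown-5 (cat.), THF, 0 °C; then 19, 0 °C → rt
Reagents that add atoms: none
Why: Horner–Wadsworth–Emmons olefination with a benzylic phosphonate should give the (E)-styrene because the adducts equilibrate before elimination; the excess anion absorbs the free hydroxyl.

**Step 13**
Reactants: 22 tris-silyl ether
Product: 23 4-[(1E)-3-{(2R,3S,5R)-5-[(R)-hydroxy(4-hydroxyphenyl)methyl]-2-(4-hydroxyphenyl)oxan-3-yl}prop-1-en-1-yl]phenol (CNP0182155.1)
Conditions: n-Bu4NF, AcOH (1:1), THF, 0 °C → rt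
Reagents that add atoms: none
Why: Fluoride cleaves the three aryl silyl ethers, and the acetic acid buffer should keep the 4-hydroxybenzylic ether and alcohol from base-induced quinone methide formation, so C2 and the carbinol keep their configuration.

**Compound list**

1 | 4-hydroxybenzaldehyde | O=Cc1ccc(O)cc1 | starting material
2 | 4-(triisopropylsilyloxy)benzaldehyde | O=Cc1ccc(O[Si](C(C)C)(C(C)C)C(C)C)cc1 | intermediate
3 | [4-(dimethoxymethyl)phenoxy]triisopropylsilane | COC(OC)c1ccc(O[Si](C(C)C)(C(C)C)C(C)C)cc1 | intermediate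
4 | (4R)-4-benzyl-1,3-oxazolidin-2-one | O=C1N[C@H](Cc2ccccc2)CO1 | starting material
5 | methyl 5-chloro-5-oxopentanoate | COC(=O)CCCC(Cl)=O | starting material
6 | methyl 5-[(4R)-4-benzyl-2-oxo-1,3-oxazolidin-3-yl]-5-oxopentanoate | COC(=O)CCCC(=O)N1[C@H](Cc2ccccc2)COC1=O | intermediate
7 | methyl (4S,5R)-4-{[(4R)-4-benzyl-2-oxo-1,3-oxazolidin-3-yl]carbonyl}-5-[4-(triisopropylsilyloxy)phenyl]-5-(trimethylsilyloxy)pentanoate | COC(=O)CC[C@@H]([C@@H](O[Si](C)(C)C)c1ccc(O[Si](C(C)C)(C(C)C)C(C)C)cc1)C(=O)N1[C@H](Cc2ccccc2)COC1=O | intermediate (not isolated)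
8 | methyl (4S,5R)-4-{[(4R)-4-benzyl-2-oxo-1,3-oxazolidin-3-yl]carbonyl}-5-hydroxy-5-[4-(triisopropylsilyloxy)phenyl]pentanoate | COC(=O)CC[C@@H]([C@@H](O)c1ccc(O[Si](C(C)C)(C(C)C)C(C)C)cc1)C(=O)N1[C@H](Cc2ccccc2)COC1=O | intermediate
9 | (2S)-2-{(R)-hydroxy[4-(triisopropylsilyloxy)phenyl]methyl}-5-methoxy-5-oxopentanoic acid | COC(=O)CC[C@@H]([C@@H](O)c1ccc(O[Si](C(C)C)(C(C)C)C(C)C)cc1)C(=O)O | intermediate (not isolated)
10 | (2R,3S)-6-oxo-2-[4-(triisopropylsilyloxy)phenyl]oxane-3-carboxylic acid | O=C1CC[C@@H]([C@@H](O1)c2ccc(O[Si](C(C)C)(C(C)C)C(C)C)cc2)C(=O)O | intermediate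
11 | (5R,6R)-5-(hydroxymethyl)-6-[4-(triisopropylsilyloxy)phenyl]oxan-2-one | O=C1CC[C@@H]([C@@H](O1)c2ccc(O[Si](C(C)C)(C(C)C)C(C)C)cc2)CO | intermediate
12 | (5R,6R)-5-({methoxy[4-(triisopropylsilyloxy)phenyl]methoxy}methyl)-6-[4-(triisopropylsilyloxy)phenyl]oxan-2-one, both acetal epimers | O=C1CC[C@@H]([C@@H](O1)c2ccc(O[Si](C(C)C)(C(C)C)C(C)C)cc2)COC(OC)c3ccc(O[Si](C(C)C)(C(C)C)C(C)C)cc3 | intermediate
13 | {[(2R,3R)-3-({methoxy[4-(triisopropylsilyloxy)phenyl]methoxy}methyl)-2-[4-(triisopropylsilyloxy)phenyl]-3,4-dihydro-2H-pyran-6-yl]oxy}trimethylsilane | C[Si](C)(C)OC1=CC[C@@H]([C@@H](O1)c2ccc(O[Si](C(C)C)(C(C)C)C(C)C)cc2)COC(OC)c3ccc(O[Si](C(C)C)(C(C)C)C(C)C)cc3 | intermediate (not isolated)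
14 | oxocarbenium triflate formed from 13 by loss of methoxide (O-alkylated 4-(triisopropylsilyloxy)benzaldehyde) | C[Si](C)(C)OC1=CC[C@@H]([C@@H](O1)c2ccc(O[Si](C(C)C)(C(C)C)C(C)C)cc2)C[O+]=Cc3ccc(O[Si](C(C)C)(C(C)C)C(C)C)cc3.[O-]S(=O)(=O)C(F)(F)F | intermediate (not isolated)
15 | (1S,4R,5R,8R)-4,8-bis[4-(triisopropylsilyloxy)phenyl]-3,7-dioxabicyclo[3.3.1]nonan-2-one | O=C1[C@H]2C[C@@H]([C@@H](O1)c3ccc(O[Si](C(C)C)(C(C)C)C(C)C)cc3)CO[C@H]2c4ccc(O[Si](C(C)C)(C(C)C)C(C)C)cc4 | intermediate
16 | (1S,4R,5R,8R)-4,8-bis[4-(triisopropylsilyloxy)phenyl]-3,7-dioxabicyclo[3.3.1]nonan-2-ol, both lactol epimers | OC1[C@H]2C[C@@H]([C@@H](O1)c3ccc(O[Si](C(C)C)(C(C)C)C(C)C)cc3)CO[C@H]2c4ccc(O[Si](C(C)C)(C(C)C)C(C)C)cc4 | intermediate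
17 | (methoxymethyl)triphenylphosphonium chloride | COC[P+](c1ccccc1)(c1ccccc1)c1ccccc1.[Cl-] | starting material
18 | (R)-{(3R,5R,6R)-5-(2-methoxyethenyl)-6-[4-(triisopropylsilyloxy)phenyl]oxan-3-yl}[4-(triisopropylsilyloxy)phenyl]methanol, E/Z mixture | COC=C[C@H]1C[C@@H]([C@@H](O)c2ccc(O[Si](C(C)C)(C(C)C)C(C)C)cc2)CO[C@H]1c3ccc(O[Si](C(C)C)(C(C)C)C(C)C)cc3 | intermediate (not isolated)
19 | 2-{(2R,3R,5R)-5-{(R)-hydroxy[4-(triisopropylsilyloxy)phenyl]methyl}-2-[4-(triisopropylsilyloxy)phenyl]oxan-3-yl}acetaldehyde | O=CC[C@H]1C[C@@H]([C@@H](O)c2ccc(O[Si](C(C)C)(C(C)C)C(C)C)cc2)CO[C@H]1c3ccc(O[Si](C(C)C)(C(C)C)C(C)C)cc3 | intermediate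
20 | diethyl (4-hydroxybenzyl)phosphonate | CCOP(=O)(Cc1ccc(O)cc1)OCC | starting material
21 | diethyl [4-(triisopropylsilyloxy)benzyl]phosphonate | CCOP(=O)(Cc1ccc(O[Si](C(C)C)(C(C)C)C(C)C)cc1)OCC | intermediate
22 | (R)-[4-(triisopropylsilyloxy)phenyl]{(3R,5S,6R)-6-[4-(triisopropylsilyloxy)phenyl]-5-{(2E)-3-[4-(triisopropylsilyloxy)phenyl]prop-2-en-1-yl}oxan-3-yl}methanol | CC(C)[Si](Oc1ccc(/C=C/C[C@H]2C[C@@H]([C@@H](O)c3ccc(O[Si](C(C)C)(C(C)C)C(C)C)cc3)CO[C@H]2c4ccc(O[Si](C(C)C)(C(C)C)C(C)C)cc4)cc1)(C(C)C)C(C)C | intermediate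
23 | 4-[(1E)-3-{(2R,3S,5R)-5-[(R)-hydroxy(4-hydroxyphenyl)methyl]-2-(4-hydroxyphenyl)oxan-3-yl}prop-1-en-1-yl]phenol | Oc1ccc(/C=C/C[C@H]2C[C@@H]([C@@H](O)c3ccc(O)cc3)CO[C@H]2c2ccc(O)cc2)cc1 | target

**Step count**

Total: 13 steps. Longest linear sequence: 10 steps (3, 4, 5, 6, 7, 8, 9, 10, 12, 13; the sequence that starts with step 1 is equally long).

**Steps most likely to fail**

Step 8. The acetal may ionise with loss of the lactone-bearing alkoxide and then add intermolecularly. The chair preference at C2 may be poor. The Lewis acid may ionise the benzylic lactone C–O bond. The fallback sets out from 11 and returns at 15, and brings C2 in one oxidation level higher. Aldehyde 2 is oxidised (NaClO2, NaH2PO4, 2-methyl-2-butene) to 4-(triisopropylsilyloxy)benzoic acid F1. Esterification with 11 (DCC, DMAP) gives {(2R,3R)-6-oxo-2-[4-(triisopropylsilyloxy)phenyl]oxan-3-yl}methyl 4-(triisopropylsilyloxy)benzoate F2. LiN(i-Pr)2 (2.2 equiv, THF, −78 → 0 °C) should drive an intramolecular Claisen-type acyl transfer from oxygen to C3 (Baker–Venkataraman type). Its tetrahedral intermediate is the bridged hemiketal (1S,4R,5R)-8-hydroxy-4,8-bis[4-(triisopropylsilyloxy)phenyl]-3,7-dioxabicyclo[3.3.1]nonan-2-one F3. Et3SiH/BF3·OEt2 (CH2Cl2, −40 °C) reduces F3 through the cyclic 2-aryl oxocarbenium ion with axial hydride delivery, which leaves the aryl group equatorial and gives 15.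

Step 10. The transient α-branched aldehyde may epimerise at C3 under the basic ylide conditions. The acid hydrolysis may ionise a benzylic C–O bond or stall at a cyclic acetal. The fallback sets out from 15 and returns at 23, and avoids both the aldehyde and the acid. LiAlH4 (THF, 0 °C) reduces 15 to {(2R,3R,5R)-5-{(R)-hydroxy[4-(triisopropylsilyloxy)phenyl]methyl}-2-[4-(triisopropylsilyloxy)phenyl]oxan-3-yl}methanol F4. The primary hydroxyl is converted selectively (I2, PPh3, imidazole, 0 °C) into (R)-{(3R,5S,6R)-5-(iodomethyl)-6-[4-(triisopropylsilyloxy)phenyl]oxan-3-yl}[4-(triisopropylsilyloxy)phenyl]methanol F5. Copper-catalysed coupling with excess vinylmagnesium bromide (CuI, THF, −30 °C) gives (R)-{(3R,5S,6R)-5-(prop-2-en-1-yl)-6-[4-(triisopropylsilyloxy)phenyl]oxan-3-yl}[4-(triisopropylsilyloxy)phenyl]methanol F6. Cross-metathesis with commercial 4-(tert-butyldimethylsilyloxy)styrene (second-generation Grubbs catalyst, CH2Cl2, 40 °C) gives the (E)-styrene with one tert-butyldimethylsilyl and two triisopropylsilyl ethers F7. n-Bu4NF/AcOH then removes all three silyl groups to give 23.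

Step 7. The transacetalisation is an equilibrium and may stop at a mixture. The acid may promote migration of the lactone acyl group to the primary hydroxyl. The mixed acetal may hydrolyse on isolation. The fallback sets out from 3 and 11 and returns at 12, and replaces the equilibrium by an irreversible O-alkylation. Acetyl chloride (cat. ZnCl2, CH2Cl2, 0 °C) converts 3 into {4-[chloro(methoxy)methyl]phenoxy}triisopropylsilane F8, which is used at once to alkylate 11 in the presence of i-Pr2NEt (CH2Cl2, −40 °C) and gives 12 under basic conditions.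

**Further compounds**

F1 | step 8 | 4-(triisopropylsilyloxy)benzoic acid | OC(=O)c1ccc(O[Si](C(C)C)(C(C)C)C(C)C)cc1
F2 | step 8 | {(2R,3R)-6-oxo-2-[4-(triisopropylsilyloxy)phenyl]oxan-3-yl}methyl 4-(triisopropylsilyloxy)benzoate | O=C1CC[C@@H]([C@@H](O1)c2ccc(O[Si](C(C)C)(C(C)C)C(C)C)cc2)COC(=O)c3ccc(O[Si](C(C)C)(C(C)C)C(C)C)cc3
F3 | step 8 | (1S,4R,5R)-8-hydroxy-4,8-bis[4-(triisopropylsilyloxy)phenyl]-3,7-dioxabicyclo[3.3.1]nonan-2-one | O=C1[C@H]2C[C@@H]([C@@H](O1)c3ccc(O[Si](C(C)C)(C(C)C)C(C)C)cc3)COC2(O)c4ccc(O[Si](C(C)C)(C(C)C)C(C)C)cc4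
F4 | step 10 | {(2R,3R,5R)-5-{(R)-hydroxy[4-(triisopropylsilyloxy)phenyl]methyl}-2-[4-(triisopropylsilyloxy)phenyl]oxan-3-yl}methanol | OC[C@H]1C[C@@H]([C@@H](O)c2ccc(O[Si](C(C)C)(C(C)C)C(C)C)cc2)CO[C@H]1c3ccc(O[Si](C(C)C)(C(C)C)C(C)C)cc3
F5 | step 10 | (R)-{(3R,5S,6R)-5-(iodomethyl)-6-[4-(triisopropylsilyloxy)phenyl]oxan-3-yl}[4-(triisopropylsilyloxy)phenyl]methanol | IC[C@H]1C[C@@H]([C@@H](O)c2ccc(O[Si](C(C)C)(C(C)C)C(C)C)cc2)CO[C@H]1c3ccc(O[Si](C(C)C)(C(C)C)C(C)C)cc3
F6 | step 10 | (R)-{(3R,5S,6R)-5-(prop-2-en-1-yl)-6-[4-(triisopropylsilyloxy)phenyl]oxan-3-yl}[4-(triisopropylsilyloxy)phenyl]methanol | C=CC[C@H]1C[C@@H]([C@@H](O)c2ccc(O[Si](C(C)C)(C(C)C)C(C)C)cc2)CO[C@H]1c3ccc(O[Si](C(C)C)(C(C)C)C(C)C)cc3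
F7 | step 10 | (R)-{(3R,5S,6R)-5-{(2E)-3-[4-(tert-butyldimethylsilyloxy)phenyl]prop-2-en-1-yl}-6-[4-(triisopropylsilyloxy)phenyl]oxan-3-yl}[4-(triisopropylsilyloxy)phenyl]methanol | CC(C)(C)[Si](C)(C)Oc1ccc(/C=C/C[C@H]2C[C@@H]([C@@H](O)c3ccc(O[Si](C(C)C)(C(C)C)C(C)C)cc3)CO[C@H]2c4ccc(O[Si](C(C)C)(C(C)C)C(C)C)cc4)cc1
F8 | step 7 | {4-[chloro(methoxy)methyl]phenoxy}triisopropylsilane | COC(Cl)c1ccc(O[Si](C(C)C)(C(C)C)C(C)C)cc1
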